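**Plan**
- Retrosynthesis: the B6–H bond is traced back to a B6–N bond (hydrodediazoniation). The B3–Br and B5–Br bonds are then cut together (one double bromination of an acetanilide). Further back: B6–N (nitration), B1–O (Dakin oxidation), the diaryl ether C–O bond (SNAr), and the phenolic C–O and the O–CH3 bonds of ring A.
- Forward: both benzene rings are bought. The ring A phenol is made from 3,5-dibromosalicylaldehyde (O-methylation, Dakin) and joined to ring B by fluoride displacement on 4-bromo-2-fluorobenzaldehyde. Dakin oxidation, nitration, reduction, N-acetylation, double bromination, amide hydrolysis and deamination follow.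
- Enabling feature: ring B carries OH at B1, O-aryl at B2, Br at B3, B4 and B5, and H at B6. The B3 and B5 bromines are meta to the hydroxyl while its ortho carbon B6 is bare, a pattern the phenol cannot direct. An acetamido group parked at B6 is ortho to B5 and para to B3, directs both bromines, and is then erased.
- Stereochemistry: none; the target has no stereocentre.

Key step: step 8

Remark: ring B is the phenol ring, numbered from the hydroxyl carbon B1 through the aryloxy carbon B2 round to B6. Ring A is the methoxy-bearing ring: its methoxy group is flanked by the bridging oxygen on one side and a bromine on the other, and the second bromine sits para to the methoxy group. 4-Bromo-2-fluorobenzaldehyde is taken as the ring B unit so that the B4 bromine is present from the start, since fluoride ortho to a formyl group is displaced far faster than bromide para to it.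

**Step 1**
Reactants: 1 3,5-dibromo-2-hydroxybenzaldehyde
Product: 2 3,5-dibromo-2-methoxybenzaldehyde
Conditions: MeI (1.5 equiv), K2CO3, DMF, rt
Reagents that add atoms: iodomethane, CI
Why: Williamson ether synthesis; the acidic salicylaldehyde phenoxide is methylated cleanly by the small electrophile even though it is flanked by CHO and Br.

**Step 2**
Reactants: 2 3,5-dibromo-2-methoxybenzaldehyde
Product: 4 3,5-dibromo-2-methoxyphenol, via aryl formate 3 (not isolated)
Conditions: mCPBA (1.6 equiv), CH2Cl2, 40 °C; aq Na2SO3/NaHCO3 wash; then K2CO3 (cat.), MeOH, rt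
Reagents that add atoms: mCPBA (3-chloroperoxybenzoic acid), OOC(=O)c1cccc(Cl)c1
Why: Dakin-type Baeyer–Villiger oxidation, in which the peracid adds to the formyl group, the ortho-alkoxy aryl group migrates to oxygen in the Criegee adduct to give the aryl formate, and carbonate-catalysed methanolysis releases the phenol.

**Step 3**
Reactants: 4 3,5-dibromo-2-methoxyphenol; 5 4-bromo-2-fluorobenzaldehyde
Product: 6 4-bromo-2-(3,5-dibromo-2-methoxyphenoxy)benzaldehyde
Conditions: K2CO3 (1.5 equiv), DMAc, 120 °C
Reagents that add atoms: none
Why: SNAr by addition–elimination, with the phenoxide of 4 attacking the fluorine-bearing carbon ortho to the formyl group; fluoride leaves in preference to the bromide para to the aldehyde, and the unactivated bromides of ring A are inert.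

**Step 4**
Reactants: 6 4-bromo-2-(3,5-dibromo-2-methoxyphenoxy)benzaldehyde
Product: 8 4-bromo-2-(3,5-dibromo-2-methoxyphenoxy)phenol, via aryl formate 7 (not isolated)
Conditions: mCPBA (1.5 equiv), CH2Cl2, 40 °C; aq Na2SO3/NaHCO3 wash; then K2CO3 (cat.), MeOH, rt
Reagents that add atoms: mCPBA (3-chloroperoxybenzoic acid), OOC(=O)c1cccc(Cl)c1
Why: Dakin-type Baeyer–Villiger oxidation of a 2-aryloxybenzaldehyde, in which the ortho-aryloxy oxygen (coplanar, with only one ortho neighbour) raises the migratory aptitude of ring B so that the formate forms and is then cleaved by methanolysis.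

**Step 5**
Reactants: 8 4-bromo-2-(3,5-dibromo-2-methoxyphenoxy)phenol
Product: 9 4-bromo-2-(3,5-dibromo-2-methoxyphenoxy)-6-nitrophenol
Conditions: 65% HNO3 (1.05 equiv), AcOH, 10–15 °C
Reagents that add atoms: nitric acid, O[N+](=O)[O-]
Why: electrophilic nitration of a phenol, where B6 is the only free carbon ortho or para to the hydroxyl, the o-nitrophenol gains an internal hydrogen bond, and dilute acid at low temperature should avoid ipso attack at B4 and leave the deactivated ring A untouched.

**Step 6**
Reactants: 9 4-bromo-2-(3,5-dibromo-2-methoxyphenoxy)-6-nitrophenol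
Product: 10 2-amino-4-bromo-6-(3,5-dibromo-2-methoxyphenoxy)phenol
Conditions: Fe powder (5 equiv), AcOH/EtOH/H2O, 70 °C; filter, aq NaHCO3
Reagents that add atoms: none
Why: Béchamp-type dissolving-metal reduction of a nitroarene, which leaves aryl bromides intact; the air-sensitive o-aminophenol is taken on at once.

**Step 7**
Reactants: 10 2-amino-4-bromo-6-(3,5-dibromo-2-methoxyphenoxy)phenol
Product: 11 N-[5-bromo-3-(3,5-dibromo-2-methoxyphenoxy)-2-hydroxyphenyl]acetamide
Conditions: Ac2O (1.05 equiv), THF, 0 °C to rt
Reagents that add atoms: acetic anhydride, CC(=O)OC(C)=O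
Why: chemoselective N-acylation, since the amino group is far more nucleophilic than the phenol toward one equivalent of anhydride, as in the standard acetylation of aminophenols.

**Step 8**
Reactants: 11 N-[5-bromo-3-(3,5-dibromo-2-methoxyphenoxy)-2-hydroxyphenyl]acetamide
Product: 12 N-[4,5,6-tribromo-3-(3,5-dibromo-2-methoxyphenoxy)-2-hydroxyphenyl]acetamide
Conditions: Br2 (2.2 equiv), AcOH, rt to 50 °C; aq NaHSO3
Reagents that add atoms: bromine, BrBr
Why: Electrophilic aromatic bromination: Br2 attacks ring B to give arenium ions whose charge is delocalised onto the amide nitrogen, and proton loss restores the arene, the first bromine being expected para to nitrogen (B3) and the second ortho (B5). The closest known reaction is the ortho/para polybromination of acetanilides in acetic acid, reinforced here by the B2 aryloxy oxygen, to which B3 is ortho and B5 para. No ring is closed and no stereocentre is formed. The selectivity required is B3 and B5 over ring A, over ipso positions and over oxidation at N or O: in 11 every carbon ortho or para to the hydroxyl is occupied (B2 O-aryl, B4 Br, B6 N), so the phenol can only give reversible ipso adducts, which the HBr formed and the bisulfite quench should return to the arene. Ring A carries two bromines, its methoxy group is twisted out of conjugation by its two ortho neighbours and its two free carbons are meta to that group, activated only by the bridging oxygen that it shares with the electron-poor ring B, so it should not compete while bromine is held just above two equivalents. The acetyl group tempers the nitrogen enough to keep the aminophenol from being oxidised to a quinone imine.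

**Step 9**
Reactants: 12 N-[4,5,6-tribromo-3-(3,5-dibromo-2-methoxyphenoxy)-2-hydroxyphenyl]acetamide
Product: 13 2-amino-3,4,5-tribromo-6-(3,5-dibromo-2-methoxyphenoxy)phenol
Conditions: 6 M HCl/EtOH (1:2), reflux; then aq NaHCO3
Reagents that add atoms: none
Why: acid-catalysed amide hydrolysis, to which aryl ethers and aryl bromides are stable and in which protonation of the liberated amine shields the electron-rich ring.

**Step 10**
Reactants: 13 2-amino-3,4,5-tribromo-6-(3,5-dibromo-2-methoxyphenoxy)phenol
Product: 15 3,4,5-tribromo-2-(3,5-dibromo-2-methoxyphenoxy)phenol, via diazo oxide 14 (not isolated)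
Conditions: NaNO2, H2SO4, AcOH, 0–5 °C; then 50% aq H3PO2, Cu2O (cat.), 0 °C to rt
Reagents that add atoms: none
Why: diazotization of a weakly basic amine in strong acid followed by hydrodediazoniation with hypophosphorous acid (radical chain with hydrogen-atom transfer from H3PO2 to the aryl radical), the standard reductant for aminophenols whose diazonium ions equilibrate with diazo oxides.

**Compound list**
1 | 3,5-dibromo-2-hydroxybenzaldehyde (3,5-dibromosalicylaldehyde) | O=Cc1cc(Br)cc(Br)c1O | starting material
2 | 3,5-dibromo-2-methoxybenzaldehyde | COc1c(Br)cc(Br)cc1C=O | intermediate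
3 | 3,5-dibromo-2-methoxyphenyl formate | COc1c(Br)cc(Br)cc1OC=O | intermediate
4 | 3,5-dibromo-2-methoxyphenol | COc1c(Br)cc(Br)cc1O | intermediate
5 | 4-bromo-2-fluorobenzaldehyde | O=Cc1ccc(Br)cc1F | starting material
6 | 4-bromo-2-(3,5-dibromo-2-methoxyphenoxy)benzaldehyde | COc1c(Br)cc(Br)cc1Oc1cc(Br)ccc1C=O | intermediate
7 | 4-bromo-2-(3,5-dibromo-2-methoxyphenoxy)phenyl formate | COc1c(Br)cc(Br)cc1Oc1cc(Br)ccc1OC=O | intermediate
8 | 4-bromo-2-(3,5-dibromo-2-methoxyphenoxy)phenol | COc1c(Br)cc(Br)cc1Oc1cc(Br)ccc1O | intermediate
9 | 4-bromo-2-(3,5-dibromo-2-methoxyphenoxy)-6-nitrophenol | COc1c(Br)cc(Br)cc1Oc1cc(Br)cc([N+](=O)[O-])c1O | intermediate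
10 | 2-amino-4-bromo-6-(3,5-dibromo-2-methoxyphenoxy)phenol | COc1c(Br)cc(Br)cc1Oc1cc(Br)cc(N)c1O | intermediate
11 | N-[5-bromo-3-(3,5-dibromo-2-methoxyphenoxy)-2-hydroxyphenyl]acetamide | CC(=O)Nc1cc(Br)cc(Oc2cc(Br)cc(Br)c2OC)c1O | intermediate
12 | N-[4,5,6-tribromo-3-(3,5-dibromo-2-methoxyphenoxy)-2-hydroxyphenyl]acetamide | CC(=O)Nc1c(Br)c(Br)c(Br)c(Oc2cc(Br)cc(Br)c2OC)c1O | intermediate
13 | 2-amino-3,4,5-tribromo-6-(3,5-dibromo-2-methoxyphenoxy)phenol | COc1c(Br)cc(Br)cc1Oc1c(O)c(N)c(Br)c(Br)c1Br | intermediate
14 | 3,4,5-tribromo-2-diazonio-6-(3,5-dibromo-2-methoxyphenoxy)phenolate (diazo oxide) | COc1c(Br)cc(Br)cc1Oc1c([O-])c([N+]#N)c(Br)c(Br)c1Br | intermediate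
15 | 3,4,5-tribromo-2-(3,5-dibromo-2-methoxyphenoxy)phenol | COc1c(Br)cc(Br)cc1Oc1c(O)cc(Br)c(Br)c1Br | target

**Step count**
Total steps: 10. Longest linear sequence: 10 steps (1 to 15; 5 enters at step 3).

**Steps most likely to fail**

Step 8. After the first bromine has entered, the remaining site is flanked on both sides, so the second substitution may stall. Forcing it with more bromine or heat would invite ipso attack at the phenol-activated carbons, oxidative loss of ring B and bromination of ring A. The fallback sets out from 11. O-Acetylation (Ac2O, pyridine, cat. DMAP) would give 2-acetamido-4-bromo-6-(3,5-dibromo-2-methoxyphenoxy)phenyl acetate F1. Because B3 and B5 are meta to the phenolic oxygen, capping it costs little activation where it matters but closes the ipso and oxidation channels. Harder bromination (excess Br2, AcOH, 60–80 °C) should then give 2-acetamido-3,4,5-tribromo-6-(3,5-dibromo-2-methoxyphenoxy)phenyl acetate F2. The HCl/EtOH hydrolysis of step 9 cleaves ester and amide together, and the route is rejoined at 13.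

Step 10. The o-hydroxy diazonium ion loses a proton to give the stabilised diazo oxide, which may precipitate, be reduced only sluggishly and decompose by other pathways on warming, so hydrodediazoniation may be incomplete. The fallback sets out from 12. Mesylation (MsCl, Et3N, CH2Cl2) would give 2-acetamido-3,4,5-tribromo-6-(3,5-dibromo-2-methoxyphenoxy)phenyl methanesulfonate F3. Acid hydrolysis of the amide (H2SO4, EtOH/H2O, reflux), which the aryl sulfonate survives, would give 2-amino-3,4,5-tribromo-6-(3,5-dibromo-2-methoxyphenoxy)phenyl methanesulfonate F4. Diazotization (NaNO2, H2SO4, AcOH) would give 2,3,4-tribromo-5-(3,5-dibromo-2-methoxyphenoxy)-6-(methanesulfonyloxy)benzenediazonium hydrogensulfate F5, which cannot collapse to a diazo oxide and should behave like a tribromobenzenediazonium salt. Reduction with H3PO2 would give 3,4,5-tribromo-2-(3,5-dibromo-2-methoxyphenoxy)phenyl methanesulfonate F6. Cleavage of the sulfonate (KOH, MeOH/THF, 50 °C) then arrives at the target 15.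

Step 2. In the Criegee adduct, hydride migration may outrun aryl migration, because the ring is electron-poor and its methoxy group, flanked on both sides, is twisted out of conjugation; oxidation would then stop at the carboxylic acid level instead of giving the formate. The fallback sets out from 2 and uses that oxidation level deliberately. Pinnick oxidation (NaClO2, NaH2PO4, 2-methyl-2-butene, tBuOH/H2O) would give 3,5-dibromo-2-methoxybenzoic acid F7. Curtius rearrangement (DPPA, Et3N, toluene, 90 °C) would proceed through 3,5-dibromo-2-methoxybenzoyl azide F8 and 1,5-dibromo-3-isocyanato-2-methoxybenzene F9, neither isolated. Hydrolysis of the isocyanate (aq HCl, THF) would give 3,5-dibromo-2-methoxyaniline F10. Diazotization (NaNO2, aq H2SO4, 0 °C) would give 3,5-dibromo-2-methoxybenzenediazonium hydrogensulfate F11, and hydroxydediazoniation (Cu2O, Cu(NO3)2, H2O, rt) would return to the route at phenol 4.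

**Further compounds**
F1 | step 8 | 2-acetamido-4-bromo-6-(3,5-dibromo-2-methoxyphenoxy)phenyl acetate | CC(=O)Nc1cc(Br)cc(Oc2cc(Br)cc(Br)c2OC)c1OC(C)=O
F2 | step 8 | 2-acetamido-3,4,5-tribromo-6-(3,5-dibromo-2-methoxyphenoxy)phenyl acetate | CC(=O)Nc1c(Br)c(Br)c(Br)c(Oc2cc(Br)cc(Br)c2OC)c1OC(C)=O
F3 | step 10 | 2-acetamido-3,4,5-tribromo-6-(3,5-dibromo-2-methoxyphenoxy)phenyl methanesulfonate | CC(=O)Nc1c(Br)c(Br)c(Br)c(Oc2cc(Br)cc(Br)c2OC)c1OS(C)(=O)=O
F4 | step 10 | 2-amino-3,4,5-tribromo-6-(3,5-dibromo-2-methoxyphenoxy)phenyl methanesulfonate | COc1c(Br)cc(Br)cc1Oc1c(OS(C)(=O)=O)c(N)c(Br)c(Br)c1Br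
F5 | step 10 | 2,3,4-tribromo-5-(3,5-dibromo-2-methoxyphenoxy)-6-(methanesulfonyloxy)benzenediazonium hydrogensulfate | COc1c(Br)cc(Br)cc1Oc1c(OS(C)(=O)=O)c([N+]#N)c(Br)c(Br)c1Br.OS(=O)(=O)[O-]
F6 | step 10 | 3,4,5-tribromo-2-(3,5-dibromo-2-methoxyphenoxy)phenyl methanesulfonate | COc1c(Br)cc(Br)cc1Oc1c(OS(C)(=O)=O)cc(Br)c(Br)c1Br
F7 | step 2 | 3,5-dibromo-2-methoxybenzoic acid | COc1c(Br)cc(Br)cc1C(=O)O
F8 | step 2 | 3,5-dibromo-2-methoxybenzoyl azide | COc1c(Br)cc(Br)cc1C(=O)N=[N+]=[N-]
F9 | step 2 | 1,5-dibromo-3-isocyanato-2-methoxybenzene | COc1c(Br)cc(Br)cc1N=C=O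
F10 | step 2 | 3,5-dibromo-2-methoxyaniline | COc1c(Br)cc(Br)cc1N
F11 | step 2 | 3,5-dibromo-2-methoxybenzenediazonium hydrogensulfate | COc1c(Br)cc(Br)cc1[N+]#N.OS(=O)(=O)[O-]
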